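**Plan**

1. Retrosynthesis cuts, in this order: the two C–O bonds of the 1,2-dioxepane (with the tertiary C–OH), the cage bond from the benzoyl-bearing carbon C1 to the gem-dimethyl carbon C8, the C1–benzoyl and C3–prenyl bonds, the bond from ring carbon C3 to the ethano CH (C11), and one C–C(=O) bond of the six-membered ring. This leads back to methyl acetoacetate, geranyl bromide and a C10 bromo carbonate.
2. Enabling feature: the six-membered trione ring has at C3 a quaternary carbon bonded to the ethano CH that carries the peroxy CMe2 group. C3 lies 1,3 to the geranyl-bearing C5, which holds the other end of that chain, so a π-allyl terminus hanging from C5 can alkylate the enol carbon C3 and close the seven-membered ring C3–C4–C5–C6–C7–C10–C11.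
3. Forward order: acyclic keto ester → achiral six-membered trione (Claisen) → seven-membered ring by palladium (bicyclo[4.3.1]) → prenyl on C3 and benzoyl on C1 → homoadamantane cage by cationic C1–C8 closure → 1,2-dioxepane by a cobalt/oxygen radical cascade.
4. Stereochemistry: the chiral palladium catalyst desymmetrises the trione and sets C3, C5 and C11 together. C1 and C7 are dictated by the cage, prenyl can only enter exo, and C14 arises in the peroxyl ring closure.
5. C5 is made quaternary before the ring closure, because a planar tether-bearing ring carbon cannot bridge to its 1,3-neighbour and would close on itself to a spiro five-membered ring.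

Key step: step 9

**Remarks**

- Core numbering used for 14–24: C1 = ring carbon that ends up benzoylated; C2 and C9 = its two carbonyl neighbours; C3 = ring carbon between C2 and C4; C4 = carbonyl between C3 and C5; C5 = geranyl-bearing carbon; C6 = CH2 on C5; C7 = carbon bearing C8 (isopropylidene, later CMe2); C10 = CH2 between C7 and C11; C11 = CH bearing C12 (isopropenyl, later peroxy CMe2); C13–C15 = the prenyl chain on C3.
- Assumption: the (R,R) ligand is written in step 9; which ligand enantiomer delivers 15 has to be fixed in the first run, and its mirror image is used if the sense is opposite.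
- Step 10 should also give the regioisomeric enol ether (methoxy on C2). It can be carried through steps 11–13 in the same way and converges on 21.

**Step 1**
Reactants: 1 diethyl 2-(propan-2-ylidene)propanedioate
Product: 2 2-(propan-2-ylidene)propane-1,3-diol
Conditions: i-Bu2AlH (5 equiv), CH2Cl2, −78 → 0 °C; aq. potassium sodium tartrate
Reagents that add atoms: none
Why: 1,2-reduction of both conjugated esters by the aluminium hydride (ester-to-alcohol reduction) should give the allylic diol and leave the tetrasubstituted double bond alone.

**Step 2**
Reactants: 2 2-(propan-2-ylidene)propane-1,3-diol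
Product: 3 1-bromo-2-(bromomethyl)-3-methylbut-2-ene
Conditions: PBr3 (0.75 equiv), Et2O, −10 → 0 °C
Reagents that add atoms: phosphorus tribromide, BrP(Br)Br
Why: bromination of primary allylic alcohols with PBr3; the primary bromide keeps the tetrasubstituted alkene, so allylic transposition is not expected.

**Step 3**
Reactants: 4 prop-2-yn-1-ol; 3 1-bromo-2-(bromomethyl)-3-methylbut-2-ene
Product: 6 (2E)-5-(bromomethyl)-2,6-dimethylhepta-2,5-dien-1-ol, via alkenylalane alkoxide 5 (not isolated)
Conditions: AlMe3 (3 equiv), Cp2ZrCl2 (0.25 equiv), CH2Cl2, 0 → 23 °C; then 3 (3 equiv), Pd(PPh3)4 (5 mol %), THF, 23 °C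
Reagents that add atoms: trimethylaluminium, C[Al](C)C
Why: zirconium-catalysed syn-carboalumination of the alkyne (Negishi carboalumination) puts methyl and aluminium cis, and palladium-catalysed alkenyl–allyl cross-coupling with one C–Br of the excess dibromide should then give the skipped diene with the E geometry retained.

**Step 4**
Reactants: 6 (2E)-5-(bromomethyl)-2,6-dimethylhepta-2,5-dien-1-ol
Product: 7 (2E)-5-(bromomethyl)-2,6-dimethylhepta-2,5-dien-1-yl methyl carbonate
Conditions: ClCO2Me (1.3 equiv), pyridine (2 equiv), CH2Cl2, 0 °C
Reagents that add atoms: methyl chloroformate, COC(=O)Cl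
Why: O-acylation of the primary alcohol (carbonate formation) installs the leaving group for the later allylic alkylation; pyridine at 0 °C is too weak a nucleophile to consume the allylic bromide.

**Step 5**
Reactants: 8 methyl 3-oxobutanoate; 9 geranyl bromide
Product: 10 methyl (4E)-2-acetyl-5,9-dimethyldeca-4,8-dienoate (racemic)
Conditions: NaH (1.0 equiv), THF, 0 °C; 9 (0.9 equiv), 0 → 23 °C
Reagents that add atoms: none
Why: acetoacetic ester alkylation, C-alkylation of the sodium enolate by a primary allylic bromide.

**Step 6**
Reactants: 10 methyl 2-geranylacetoacetate; 7 bromo carbonate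
Product: 11 methyl 2-geranyl-2-[(4E)-6-(methoxycarbonyloxy)-5-methyl-2-(propan-2-ylidene)hex-4-en-1-yl]-3-oxobutanoate (racemic)
Conditions: NaH (1.1 equiv), THF–DMF (4:1), 0 → 23 °C
Reagents that add atoms: none
Why: second acetoacetic ester alkylation; the soft stabilised enolate displaces the allylic bromide (SN2) and should not touch the carbonate, giving the quaternary carbon that becomes C5.

**Step 7**
Reactants: 11 quaternary keto ester; 12 1-acetyl-1H-benzotriazole
Product: 13 methyl 2-geranyl-2-[(4E)-6-(methoxycarbonyloxy)-5-methyl-2-(propan-2-ylidene)hex-4-en-1-yl]-3,5-dioxohexanoate (racemic)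
Conditions: MgBr2·OEt2 (2.5 equiv), i-Pr2NEt (3 equiv), 12 (1.3 equiv), CH2Cl2, 23 °C
Reagents that add atoms: none
Why: soft-enolisation C-acylation (crossed Claisen-type) of the methyl ketone, the only enolisable position, by the N-acylbenzotriazole gives the 1,3-diketone without strong base.

**Step 8**
Reactants: 13 diketo ester
Product: 14 2-geranyl-2-[(4E)-6-(methoxycarbonyloxy)-5-methyl-2-(propan-2-ylidene)hex-4-en-1-yl]cyclohexane-1,3,5-trione (achiral, enolised)
Conditions: LiN(iPr)2 (2.3 equiv), THF, −78 → 0 °C; then 1 M HCl
Reagents that add atoms: none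
Why: intramolecular Claisen (Dieckmann-type) condensation of the terminal carbanion of the diketone dianion onto the ester closes the six-membered ring, as in polyketide-type routes to phloroglucinol-level triones; the two ring arms become identical, so the stereocentre disappears.

**Step 9**
Reactants: 14 achiral trione
Product: 15 5-geranyl-11-isopropenyl-7-(propan-2-ylidene)bicyclo[4.3.1]decane-2,4,9-trione (2-enol; H-3 and isopropenyl cis on the seven-membered ring, geranyl on the face of the six-membered ring opposite to the C6–C11 bridge)
Conditions: Pd2(dba)3·CHCl3 (2.5 mol %), (R,R)-N,N′-(cyclohexane-1,2-diyl)bis[2-(diphenylphosphino)benzamide] (7.5 mol %), CH2Cl2 (0.005 M), 23 °C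
Reagents that add atoms: none
Why: Zerovalent palladium ionises the allylic carbonate to a 2-methyl-substituted π-allyl complex, the liberated methoxide deprotonates the trione, and the enolate attacks the allyl unit on the face opposite to the metal (Tsuji–Trost allylic alkylation). The closest known reactions are the palladium-catalysed bridging allylation of dearomatised acylphloroglucinols at the ring carbon 1,3 to a tether-bearing quaternary carbon, and desymmetrising asymmetric allylic alkylations of prochiral 1,3-dicarbonyl nucleophiles. The seven-membered ring C3–C4–C5–C6–C7–C10–C11 closes 7-exo by attack on the internal allyl terminus, which leaves the isopropenyl group; this is possible because C5 is sp3 and holds the tether axial, and C5 itself can no longer act as a nucleophile. C3 and C5 become stereogenic together because the allyl unit must choose one of the two enantiotopic enol carbons, and the chiral bisphosphine controls that choice through the allyl face it presents; C11 follows from the same transition state, in which the metal-bearing propenyl unit points away from the six-membered ring, so that isopropenyl ends up cis to H-3. The step needs C- over O-allylation (O-allyl enol ethers re-ionise under palladium and funnel to the C–C product), internal over terminal attack (a seven- against a nine-membered ring) and ring closure over oligomerisation (high dilution).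

**Step 10**
Reactants: 15 bicyclic trione
Product: 16 9-O-methyl enol ether of 15 (9-methoxy-enone; C2 and C4 remain ketones)
Conditions: Me3SiCHN2 (2 equiv), toluene–MeOH (4:1), 0 °C
Reagents that add atoms: trimethylsilyldiazomethane, C[Si](C)(C)C=[N+]=[N-]
Why: O-methylation of the acidic enol by the diazoalkane gives the vinylogous ester, which protects the diketone during the two carbanion steps and supplies the enol ether nucleophile for step 13.

**Step 11**
Reactants: 16 vinylogous ester; 17 prenyl bromide
Product: 18 3-prenyl derivative of 16 (prenyl cis to isopropenyl)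
Conditions: LiN(iPr)2 (1.3 equiv), THF, −78 °C; 17 (2 equiv), −78 → −20 °C
Reagents that add atoms: none
Why: bridgehead enolate alkylation; the amide base removes H-3 between the C2 and C4 carbonyls (the C3=C2 enolate double bond lies in the three-carbon bridge of the bicyclo[4.3.1] system and is allowed), and prenyl bromide can only approach from the face opposite to the four-carbon bridge, so the C3 configuration follows from the ring fusion.

**Step 12**
Reactants: 18 prenylated vinylogous ester; 19 benzoyl chloride
Product: 20 1-benzoyl derivative of 18
Conditions: lithium 2,2,6,6-tetramethylpiperidide (1.5 equiv), THF, −78 °C; 19 (2 equiv), −78 → −40 °C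
Reagents that add atoms: none
Why: α-lithiation of the β-methoxy enone at its vinylic carbon C1 followed by C-acylation with the acid chloride, the usual way to acylate bicyclic polyprenylated vinylogous esters.

**Step 13**
Reactants: 20 benzoylated vinylogous ester
Product: 21 caged trione (homoadamantane; C1–C8 bond closed, H-7 exo, isopropenyl, prenyl and geranyl intact)
Conditions: HCO2H (98 %, neat), 10 → 23 °C
Reagents that add atoms: none
Why: proton-initiated cation–enol ether cyclisation (biomimetic cationic closure between two quaternary carbons); the tetrasubstituted alkene is protonated at C7 from outside while C1 bonds to C8 from inside (anti addition), the O-methyl oxocarbenium ion loses methyl to formate, and the cage geometry fixes C1 and C7.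

**Step 14**
Reactants: 21 caged trione
Product: 22 caged 1,2-dioxepane carrying a 2-(triethylsilylperoxy)propan-2-yl group on C14
Conditions: Co(acac)2 (10 mol %), O2 (1 atm), Et3SiH (3 equiv), ClCH2CH2Cl (0.01 M), 23 °C
Reagents that add atoms: dioxygen, O=O; triethylsilane, CC[SiH](CC)CC
Why: Mukaiyama–Isayama-type peroxidation; hydrogen-atom transfer from the cobalt hydride to the 1,1-disubstituted alkene (faster than to the three trisubstituted ones) gives the C12 radical, which takes up O2, the tertiary peroxyl radical closes 7-exo onto the prenyl double bond held cis on C3 (peroxyl radical cyclisation), and the new tertiary radical takes up a second O2 and is silylated; C14 is expected to form through a chair-like transition state with the large C15 group pseudo-equatorial, which is taken to correspond to the target.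

**Step 15**
Reactants: 22 silyl peroxide
Product: 24 CNP0148771.1 (target), via hydroperoxide 23 (not isolated)
Conditions: HCl (cat.), MeOH, 0 °C; then PPh3 (1.1 equiv), CH2Cl2, 0 °C
Reagents that add atoms: none
Why: acid-catalysed methanolysis of the silyl peroxide followed by phosphine reduction of the hydroperoxide to the alcohol, which is chemoselective over the dialkyl peroxide of the ring.

**Compound list**

1 | diethyl 2-(propan-2-ylidene)propanedioate | CCOC(=O)C(=C(C)C)C(=O)OCC | starting material
2 | 2-(propan-2-ylidene)propane-1,3-diol | OCC(=C(C)C)CO | intermediate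
3 | 1-bromo-2-(bromomethyl)-3-methylbut-2-ene | BrCC(=C(C)C)CBr | intermediate
4 | prop-2-yn-1-ol | C#CCO | starting material
5 | dimethylaluminium (E)-3-(dimethylalumanyl)-2-methylprop-2-en-1-olate | C[Al](C)/C=C(\C)CO[Al](C)C | intermediate (not isolated)
6 | (2E)-5-(bromomethyl)-2,6-dimethylhepta-2,5-dien-1-ol | OC/C(C)=C/CC(CBr)=C(C)C | intermediate
7 | (2E)-5-(bromomethyl)-2,6-dimethylhepta-2,5-dien-1-yl methyl carbonate | COC(=O)OC/C(C)=C/CC(CBr)=C(C)C | intermediate
8 | methyl 3-oxobutanoate | COC(=O)CC(C)=O | starting material
9 | geranyl bromide, (2E)-1-bromo-3,7-dimethylocta-2,6-diene | CC(C)=CCC/C(C)=C/CBr | starting material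
10 | methyl (4E)-2-acetyl-5,9-dimethyldeca-4,8-dienoate (racemic) | COC(=O)C(C/C=C(\C)CCC=C(C)C)C(C)=O | intermediate
11 | methyl 2-geranyl-2-[(4E)-6-(methoxycarbonyloxy)-5-methyl-2-(propan-2-ylidene)hex-4-en-1-yl]-3-oxobutanoate (racemic) | COC(=O)C(C/C=C(\C)CCC=C(C)C)(CC(=C(C)C)C/C=C(\C)COC(=O)OC)C(C)=O | intermediate
12 | 1-acetyl-1H-benzotriazole | CC(=O)n1nnc2ccccc21 | starting material
13 | methyl 2-geranyl-2-[(4E)-6-(methoxycarbonyloxy)-5-methyl-2-(propan-2-ylidene)hex-4-en-1-yl]-3,5-dioxohexanoate (racemic) | COC(=O)C(C/C=C(\C)CCC=C(C)C)(CC(=C(C)C)C/C=C(\C)COC(=O)OC)C(=O)CC(C)=O | intermediate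
14 | 2-geranyl-2-[(4E)-6-(methoxycarbonyloxy)-5-methyl-2-(propan-2-ylidene)hex-4-en-1-yl]cyclohexane-1,3,5-trione (achiral; triketo tautomer shown) | O=C1CC(=O)CC(=O)C1(C/C=C(\C)CCC=C(C)C)CC(=C(C)C)C/C=C(\C)COC(=O)OC | intermediate
15 | 5-geranyl-11-isopropenyl-7-(propan-2-ylidene)bicyclo[4.3.1]decane-2,4,9-trione, 2-enol; H-3 cis to isopropenyl, geranyl anti to the C6–C11 bridge | C=C(C)[C@H]1CC(=C(C)C)C[C@]2(C/C=C(\C)CCC=C(C)C)C(=O)C=C(O)[C@H]1C2=O | intermediate
16 | 9-O-methyl enol ether of 15 | C=C(C)[C@H]1CC(=C(C)C)C[C@]2(C/C=C(\C)CCC=C(C)C)C(OC)=CC(=O)[C@H]1C2=O | intermediate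
17 | prenyl bromide, 1-bromo-3-methylbut-2-ene | CC(C)=CCBr | starting material
18 | 3-prenyl derivative of 16; prenyl cis to isopropenyl | C=C(C)[C@H]1CC(=C(C)C)C[C@]2(C/C=C(\C)CCC=C(C)C)C(OC)=CC(=O)[C@@]1(CC=C(C)C)C2=O | intermediate
19 | benzoyl chloride | O=C(Cl)c1ccccc1 | starting material
20 | 1-benzoyl derivative of 18 | C=C(C)[C@H]1CC(=C(C)C)C[C@]2(C/C=C(\C)CCC=C(C)C)C(OC)=C(C(=O)c3ccccc3)C(=O)[C@@]1(CC=C(C)C)C2=O | intermediate
21 | 1-benzoyl-5-geranyl-11-isopropenyl-8,8-dimethyl-3-prenyl homoadamantane-2,4,9-trione (C1–C8 closed, H-7 exo) | CC(C)=CCC/C(C)=C/C[C@]12C[C@@H]3C[C@H](C(C)=C)[C@](CC=C(C)C)(C1=O)C(=O)[C@](C(=O)c1ccccc1)(C2=O)C3(C)C | intermediate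
22 | caged 1,2-dioxepane with 2-(triethylsilylperoxy)propan-2-yl on C14 | CC(C)=CCC/C(C)=C/C[C@]12C[C@@H]3C[C@@H]4C(C)(C)OO[C@H](C(C)(C)OO[Si](CC)(CC)CC)C[C@@]4(C1=O)C(=O)[C@](C(=O)c1ccccc1)(C2=O)C3(C)C | intermediate
23 | caged 1,2-dioxepane with 2-hydroperoxypropan-2-yl on C14 | CC(C)=CCC/C(C)=C/C[C@]12C[C@@H]3C[C@@H]4C(C)(C)OO[C@H](C(C)(C)OO)C[C@@]4(C1=O)C(=O)[C@](C(=O)c1ccccc1)(C2=O)C3(C)C | intermediate (not isolated)
24 | CNP0148771.1; (1R,3R,5S,7S,11S,14S) in the core numbering of the remarks | CC(C)=CCC/C(C)=C/C[C@]12C[C@@H]3C[C@@H]4C(C)(C)OO[C@H](C(C)(C)O)C[C@@]4(C1=O)C(=O)[C@](C(=O)c1ccccc1)(C2=O)C3(C)C | target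

**Summary**

Total step count: 15. Longest linear sequence: 14 steps (steps 1–4, then 6–15).

Steps most likely to fail:

1. Step 9. The catalyst may discriminate poorly between the two enantiotopic enol carbons, so that the ring closes with low enantiomeric excess. Fallback: setting out from 14, the closure is run without asymmetric induction under Pd(PPh3)4 in THF at high dilution (the conditions of the known bridging double allylation of phloroglucinol-derived enols). This should give 15 together with its mirror image, ent-15 F1. The two are separated by preparative chromatography on a chiral stationary phase with an acidified eluent, F1 is discarded, and the route is rejoined at 15.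

2. Step 13. Formic acid may also protonate the isopropenyl, prenyl and geranyl double bonds. That would lead to ether formation with the carbonyl oxygens, migration of the isopropenyl double bond with loss of the C11 configuration, or cyclisation of the geranyl chain. Fallback: setting out from 20, the most electron-rich alkene is activated selectively by an iodonium ion (N-iodosuccinimide, CH2Cl2, −78 °C; iodo-carbocyclisation of an alkenyl 1,3-dicarbonyl equivalent). This gives the 7-iodo cage F2 by the same anti addition, with methyl lost to succinimide. Radical deiodination with Bu3SnH and Et3B/air in toluene at −78 → 0 °C then gives 21, where the route is rejoined.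

3. Step 14. Cobalt may trap the first peroxyl radical before it cyclises, or the 7-exo closure may show poor facial selectivity at C14. Fallback: setting out from 21, the peroxidation is run at high Co(acac)2 loading so that only the open 11-[2-(triethylsilylperoxy)propan-2-yl] cage F3 is formed. Methanolysis (HCl cat., MeOH) gives the open tertiary hydroperoxide F4. F4 is then cyclised in a separate peroxyl radical chain reaction (di-tert-butyl hyponitrite, O2, tert-butyl hydroperoxide as chain-transfer agent, benzene, 30 °C) to 23, which is reduced with PPh3 as in step 15.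

**Further compounds**

F1 | step 9 | ent-15, mirror image of the bicyclic trione | C=C(C)[C@@H]1CC(=C(C)C)C[C@@]2(C/C=C(\C)CCC=C(C)C)C(=O)C=C(O)[C@@H]1C2=O
F2 | step 13 | 7-iodo derivative of the caged trione 21 | CC(C)=CCC/C(C)=C/C[C@]12C[C@]3(I)C[C@H](C(C)=C)[C@](CC=C(C)C)(C1=O)C(=O)[C@](C(=O)c1ccccc1)(C2=O)C3(C)C
F3 | step 14 | caged trione with 2-(triethylsilylperoxy)propan-2-yl on C11, prenyl intact | CC(C)=CCC/C(C)=C/C[C@]12C[C@@H]3C[C@H](C(C)(C)OO[Si](CC)(CC)CC)[C@](CC=C(C)C)(C1=O)C(=O)[C@](C(=O)c1ccccc1)(C2=O)C3(C)C
F4 | step 14 | caged trione with 2-hydroperoxypropan-2-yl on C11, prenyl intact | CC(C)=CCC/C(C)=C/C[C@]12C[C@@H]3C[C@H](C(C)(C)OO)[C@](CC=C(C)C)(C1=O)C(=O)[C@](C(=O)c1ccccc1)(C2=O)C3(C)C
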